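Readings and results are calculated with made-up constants.

Halve the reagent charges first: once it is all in, the solution of starting material brings the volume to twice the start, in both runs and both new flasks.

| flask | starting material | reagent | remark | time |
|---|---|---|---|---|
| spring | 0.50 M (fed, over 2.0 min) | 0.27 M | run made earlier; the fed solution adds 1.0 times the starting volume |  |
| dawn | 0.50 M (fed, over 2.0 min) | 0.61 M | run made earlier; the fed solution adds 1.0 times the starting volume |  |
| alpha | 0.50 M | 0.200 M | everything together at the start, the whole solution of starting material included, so that from the start the volume is larger by 1.0 times the starting volume | 40 min |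
| beta | 0.50 M (fed, over 2.0 min) | 0.550 M | the fed solution adds 1.0 times the starting volume | 40 min |

| run | time / min | target / % |
|---|---|---|
| spring | 1.50 | 0.1 |
| spring | 4.00 | 0.2 |
| spring | 8.00 | 3.4 |
| spring | 20.0 | 6.8 |
| dawn | 5.00 | 3.9 |
| dawn | 10.0 | 6.7 |
| dawn | 15.0 | 10.2 |
| dawn | 20.0 | 13.5 |

(each reading ± 1 percentage point)

1. which of the two ends with the higher amount of target, in percent of the starting material charged ("neither" if they lie within 2 percentage points) (alpha / beta / neither)
2. target at the end, in percent of the starting material charged, alpha
3. target at the end, in percent of the starting material charged, beta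

- every charge counts on the volume at the start, and the solution that is fed holds the whole dose
- percentages count the whole charge, also what has not yet gone in

So spring works with c = 0.135 M of reagent and dawn with 0.305 M. Column against column, at 20.0 min dawn reads twice the target of spring, on 2.26 times the reagent, so I let the reagent scale the rate.

I reckon with f, the fraction of the charge not yet target. If each minute takes the same share of f, and that share is k·c, then k = −ln(f)/(c·t), a pseudo-first-order reading with c held. I use the last row of each column, its largest reading. Spring leaves f = 93.2%, so k = 0.0261 M⁻¹ min⁻¹. Dawn leaves 86.5%, so k = 0.0238 M⁻¹ min⁻¹. Their mean is 0.0249 M⁻¹ min⁻¹, the loss of ln f per reagent-minute.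

For 40 min my reckoning gives alpha 9.49% and beta 24.0%. Beta leads by 15 percentage points, well over the margin of 2 points.

The forecast says beta, with 8.7% for alpha and 22% for beta: “Beta ends clearly higher.” My beta stands above its figure: I hold c fixed, where the forecast has beta slow as reagent is used up.

The flask gives beta: alpha 9.69%, beta 21.8%.

    starting material + reagent ⇌ intermediate A (K = 0.950 M⁻¹, k = 0.199 M⁻¹ min⁻¹)
    intermediate A → intermediate B (k = 0.759 min⁻¹)
    intermediate A → target (k = 0.159 min⁻¹)
    intermediate B ⇌ target (K = 2.90, k = 0.0104 min⁻¹)

Back in the rule, these ends give k = 0.0255 M⁻¹ min⁻¹ for alpha and 0.0224 M⁻¹ min⁻¹ for beta, beside the 0.0249 M⁻¹ min⁻¹ from the runs. For a further flask, like alpha but with 0.80 M of reagent, k gives 32.9% against a simulated 28.0%. Beta is not at rest at 40.0 min: it holds starting material 34.7%, intermediate B 42.8%, and reagent 40.6% of its own charge. At ten times the time, k gives beta 93.6%, while the flask holds 71.6% target and intermediate B 26.1%. Alpha then holds target 29.6%, intermediate B 10.4%, reagent 0% of its own charge, and starting material 60.0%.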